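**Retrosynthetic overview**
1. The ester C–O bond is cut last (oleic acid plus the C20 alcohol). The alcohol is cut between C8 and C9 of its nonadienyl chain into two C10 halves: (S)-α-cyclogeranyl phenyl sulfone and (2E,6E)-8-bromogeranyl acetate.
2. Ring numbering used here: C1 stereocentre, C2 methyl-bearing alkene carbon, C3 vinylic CH, C4 and C5 methylenes, C6 gem-dimethyl carbon. C1 is set by 1,3-chirality transfer (allylic diazene retro-ene) from a carbinol at C3, itself set by oxazaborolidine reduction of a 2,4,4-trimethyl-3-(sulfonylmethyl)cyclohex-2-enone.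
3. Key disconnection: ring bonds C3–C4 and C5–C6 are cut together, so the cyclohexenone becomes a cyclobutenone plus ethylene (two-carbon ring expansion).
4. Enabling feature: C4–C5 is an unsubstituted CH2–CH2 between vinylic C3 and quaternary C6, that is, one ethylene. With C3 raised to C=O, the atoms C3–C2–C1–C6 form a cyclobutenone whose strained acyl–C(sp3) bond C3–C6 can open, and the quaternary C6 blocks aromatisation.
5. Ring order: the four-membered ring is made first (ketene plus ynol ether [2+2]) and is then expanded to the six-membered ring, the only ring of the target.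

Key step: step 3

Remark on the chemistry: 1-ethoxyprop-1-yne is taken as a purchasable ynol ether, and the facial sense of the oxazaborolidine reduction in step 4 is assigned by the usual large/small-group model for 2-alkylcyclohex-2-enones.

**Step 1**
Reactants: 1 isobutyryl chloride; 2 1-ethoxyprop-1-yne
Product: 4 3-ethoxy-2,4,4-trimethylcyclobut-2-en-1-one, via dimethylketene 3 (not isolated)
Conditions: Et3N, Et2O, reflux
Reagents that add atoms: none
Why: Ketene–ynol ether [2+2] cycloaddition: dimethylketene, formed in situ by dehydrochlorination of 1, is attacked at its carbonyl carbon by the nucleophilic methyl-bearing carbon of 2 and closes at the ethoxy-bearing carbon, which puts C=O next to C–CH3 and CMe2 next to C–OEt; no stereocentre is formed.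

**Step 2**
Reactants: 4 3-ethoxy-2,4,4-trimethylcyclobut-2-en-1-one; 5 methyl phenyl sulfone
Product: 8 2,4,4-trimethyl-3-[(phenylsulfonyl)methyl]cyclobut-2-en-1-one, via (phenylsulfonyl)methyllithium 6 (not isolated), via carbinol adduct 7 (not isolated)
Conditions: 5, n-BuLi, THF, −78 °C; then 4, −78 °C; then 2 M aq. HCl, 0 °C to rt
Reagents that add atoms: water, O (oxygen of the new carbonyl group)
Why: Stork–Danheiser-type sequence known for 3-alkoxycyclobutenones: the α-sulfonyl carbanion adds 1,2 to the vinylogous ester carbonyl and aqueous acid hydrolyses the enol ether with loss of water from the carbinol, so the carbonyl group moves to the former C–OEt carbon next to CMe2; the carbinol stereocentre of 7 is erased.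

**Step 3**
Reactants: 8 2,4,4-trimethyl-3-[(phenylsulfonyl)methyl]cyclobut-2-en-1-one; 9 ethylene
Product: 10 2,4,4-trimethyl-3-[(phenylsulfonyl)methyl]cyclohex-2-en-1-one
Conditions: [Rh(C2H4)2Cl]2 (5 mol %), P[3,5-(CF3)2C6H3]3 (20 mol %), ethylene (30 bar), toluene, 60 °C
Reagents that add atoms: none
Why: Proposed new method: monovalent rhodium is expected to insert into the strained acyl–C(sp3) bond between the carbonyl carbon and the CMe2 carbon of 8 (equivalently, to trap the vinylketene of its 4π ring opening as an η4 complex), giving a rhodacyclopentenone of trivalent rhodium; ethylene then inserts into the Rh–acyl bond and C–C reductive elimination at the allylic CMe2 terminus follows (or the two events in the opposite order), so the carbonyl carbon gains one CH2 and the gem-dimethyl carbon the other. The closest known reaction types are the rhodium-catalysed coupling of cyclobutenones with strained or electron-poor alkenes to six-membered rings, the rhodium-catalysed "cut-and-sew" insertion of olefins into cyclobutanones, and the insertion of ethylene gas into the acyl–carbon bond of 1-indanones; the new element is the pairing of ethylene with a 4,4-dialkylcyclobutenone. The six-membered ring is closed by reductive elimination from a seven-membered rhodacycle, a two-carbon ring expansion that amounts to a formal [4+2] of the vinylketene four-atom unit with ethylene. No stereocentre is formed; the step places C=O on the future vinylic CH and the tetrasubstituted alkene between the methyl-bearing carbon and the future stereocentre, which is what steps 4 and 5 need. The selectivity needed is ethylene insertion over β-hydride elimination from the methyl groups on the metal-bound CMe2 carbon, over decarbonylation and over thermal 1,5-hydrogen shift of free vinylketene. The quaternary CMe2 carbon excludes phenol formation, ethylene is symmetrical so no regiochemistry arises, and the high ethylene pressure, the electron-poor phosphine (faster reductive elimination) and the low temperature are chosen to favour insertion.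

**Step 4**
Reactants: 10 2,4,4-trimethyl-3-[(phenylsulfonyl)methyl]cyclohex-2-en-1-one
Product: 11 (1R)-2,4,4-trimethyl-3-[(phenylsulfonyl)methyl]cyclohex-2-en-1-ol
Conditions: (S)-1-methyl-3,3-diphenyltetrahydro-1H,3H-pyrrolo[1,2-c][1,3,2]oxazaborole ((S)-Me-CBS, 20 mol %), catecholborane, toluene, −78 °C; then aq. NaOH
Reagents that add atoms: none
Why: Corey–Bakshi–Shibata reduction: the methyl-bearing alkene carbon acts as the large group and the ring CH2 as the small one, so the (S)-oxazaborolidine should deliver hydride to the face that gives the (1R)-carbinol, and catecholborane reduces only the carbonyl group.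

**Step 5**
Reactants: 11 (1R)-2,4,4-trimethyl-3-[(phenylsulfonyl)methyl]cyclohex-2-en-1-ol
Product: 14 ({[(1S)-2,6,6-trimethylcyclohex-2-en-1-yl]methyl}sulfonyl)benzene [(S)-α-cyclogeranyl phenyl sulfone], via allylic sulfonylhydrazine 12 (not isolated), via allylic diazene 13 (not isolated)
Conditions: 2-nitrobenzenesulfonohydrazide (NBSH), PPh3, DEAD, THF, −30 °C; then rt
Reagents that add atoms: none
Why: Myers reductive 1,3-transposition: Mitsunobu displacement by the sulfonylhydrazide inverts the carbinol carbon, loss of the sulfinic acid gives the allylic diazene, and its retro-ene loss of N2 delivers hydrogen suprafacially to the sulfonylmethyl-bearing alkene carbon on the face anti to the former OH group, so the alkene moves into the trisubstituted position and the (S) stereocentre is set by 1,3-chirality transfer from the carbinol.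

**Step 6**
Reactants: 15 geranyl acetate
Product: 16 (2E,6E)-8-hydroxy-3,7-dimethylocta-2,6-dien-1-yl acetate
Conditions: SeO2 (10 mol %), t-BuOOH, 2-hydroxybenzoic acid (10 mol %), CH2Cl2, rt
Reagents that add atoms: tert-butyl hydroperoxide, CC(C)(C)OO (terminal source of the new oxygen, relayed by SeO2, O=[Se]=O)
Why: Riley-type allylic oxidation with catalytic SeO2 (ene reaction followed by [2,3]-sigmatropic shift) should pick the (E)-methyl group of the electron-richer distal alkene, the 2,3-alkene being deactivated by the allylic acetate; alkene geometry is kept and no stereocentre is formed.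

**Step 7**
Reactants: 16 (2E,6E)-8-hydroxy-3,7-dimethylocta-2,6-dien-1-yl acetate
Product: 17 (2E,6E)-8-bromo-3,7-dimethylocta-2,6-dien-1-yl acetate
Conditions: CBr4, PPh3, CH2Cl2, 0 °C
Reagents that add atoms: carbon tetrabromide, BrC(Br)(Br)Br
Why: Appel reaction: SN2 displacement of the oxyphosphonium by bromide at the primary allylic carbon, mild enough to keep the acetate and the (E) geometry.

**Step 8**
Reactants: 14 (S)-α-cyclogeranyl phenyl sulfone; 17 (2E,6E)-8-bromo-3,7-dimethylocta-2,6-dien-1-yl acetate
Product: 19 (2E,6E)-3,7-dimethyl-9-(phenylsulfonyl)-9-[(1S)-2,6,6-trimethylcyclohex-2-en-1-yl]nona-2,6-dien-1-yl acetate (both epimers at C9), via lithiated sulfone 18 (not isolated)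
Conditions: 14, n-BuLi, THF–HMPA, −78 °C; then 17, −78 to −40 °C
Reagents that add atoms: none
Why: Alkylation of an α-sulfonyl carbanion by a primary allylic bromide (the classical sulfone coupling of terpenoid halves) should be far faster at −78 °C than attack on the acetate; the ring stereocentre is not acidic and stays untouched, while the new sulfone-bearing centre forms as both epimers and is erased in step 9.

**Step 9**
Reactants: 19 (2E,6E)-3,7-dimethyl-9-(phenylsulfonyl)-9-[(1S)-2,6,6-trimethylcyclohex-2-en-1-yl]nona-2,6-dien-1-yl acetate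
Product: 21 (2E,6E)-3,7-dimethyl-9-[(1S)-2,6,6-trimethylcyclohex-2-en-1-yl]nona-2,6-dien-1-ol, via desulfonylated acetate 20 (not isolated)
Conditions: Na(Hg) (6 % Na), Na2HPO4, THF–MeOH, −20 °C; then K2CO3, MeOH, rt
Reagents that add atoms: none
Why: Reductive desulfonylation by electron transfer from sodium amalgam under phosphate buffer, followed by base-catalysed methanolysis of the acetate in the same pot; the isolated trisubstituted alkenes and the ring stereocentre are inert to both.

**Step 10**
Reactants: 21 (2E,6E)-3,7-dimethyl-9-[(1S)-2,6,6-trimethylcyclohex-2-en-1-yl]nona-2,6-dien-1-ol; 22 oleic acid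
Product: 23 (2E,6E)-3,7-dimethyl-9-[(1S)-2,6,6-trimethylcyclohex-2-en-1-yl]nona-2,6-dien-1-yl (9Z)-octadec-9-enoate
Conditions: N-(3-dimethylaminopropyl)-N'-ethylcarbodiimide hydrochloride (EDC·HCl), 4-(dimethylamino)pyridine (DMAP, 10 mol %), CH2Cl2, 0 °C to rt
Reagents that add atoms: none
Why: Steglich esterification of a primary allylic alcohol under neutral conditions that leave the (Z) alkene of oleic acid and the three trisubstituted alkenes untouched.

**Compound list**
1 | isobutyryl chloride | CC(C)C(=O)Cl | starting material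
2 | 1-ethoxyprop-1-yne | CCOC#CC | starting material
3 | dimethylketene | CC(C)=C=O | intermediate (not isolated)
4 | 3-ethoxy-2,4,4-trimethylcyclobut-2-en-1-one | CCOC1=C(C)C(=O)C1(C)C | intermediate
5 | methyl phenyl sulfone | CS(=O)(=O)c1ccccc1 | starting material
6 | (phenylsulfonyl)methyllithium | [Li]CS(=O)(=O)c1ccccc1 | intermediate (not isolated)
7 | 3-ethoxy-2,4,4-trimethyl-1-[(phenylsulfonyl)methyl]cyclobut-2-en-1-ol (racemic; lithium alkoxide in the flask) | CCOC1=C(C)C(O)(CS(=O)(=O)c2ccccc2)C1(C)C | intermediate (not isolated)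
8 | 2,4,4-trimethyl-3-[(phenylsulfonyl)methyl]cyclobut-2-en-1-one | CC1=C(CS(=O)(=O)c2ccccc2)C(C)(C)C1=O | intermediate
9 | ethylene | C=C | starting material
10 | 2,4,4-trimethyl-3-[(phenylsulfonyl)methyl]cyclohex-2-en-1-one | CC1=C(CS(=O)(=O)c2ccccc2)C(C)(C)CCC1=O | intermediate
11 | (1R)-2,4,4-trimethyl-3-[(phenylsulfonyl)methyl]cyclohex-2-en-1-ol | O[C@@H]1CCC(C)(C)C(CS(=O)(=O)c2ccccc2)=C1C | intermediate
12 | 2-nitro-N-{(1S)-2,4,4-trimethyl-3-[(phenylsulfonyl)methyl]cyclohex-2-en-1-yl}benzenesulfonohydrazide | NN([C@H]1CCC(C)(C)C(CS(=O)(=O)c2ccccc2)=C1C)S(=O)(=O)c1ccccc1[N+](=O)[O-] | intermediate (not isolated)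
13 | {(1S)-2,4,4-trimethyl-3-[(phenylsulfonyl)methyl]cyclohex-2-en-1-yl}diazene | N=N[C@H]1CCC(C)(C)C(CS(=O)(=O)c2ccccc2)=C1C | intermediate (not isolated)
14 | ({[(1S)-2,6,6-trimethylcyclohex-2-en-1-yl]methyl}sulfonyl)benzene, (S)-α-cyclogeranyl phenyl sulfone | O=S(=O)(C[C@@H]1C(C)=CCCC1(C)C)c1ccccc1 | intermediate
15 | geranyl acetate, (2E)-3,7-dimethylocta-2,6-dien-1-yl acetate | CC(C)=CCC/C(C)=C/COC(C)=O | starting material
16 | (2E,6E)-8-hydroxy-3,7-dimethylocta-2,6-dien-1-yl acetate | CC(=O)OC/C=C(\C)CC/C=C(\C)CO | intermediate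
17 | (2E,6E)-8-bromo-3,7-dimethylocta-2,6-dien-1-yl acetate | CC(=O)OC/C=C(\C)CC/C=C(\C)CBr | intermediate
18 | {(phenylsulfonyl)[(1S)-2,6,6-trimethylcyclohex-2-en-1-yl]methyl}lithium | [Li]C([C@@H]1C(C)=CCCC1(C)C)S(=O)(=O)c1ccccc1 | intermediate (not isolated)
19 | (2E,6E)-3,7-dimethyl-9-(phenylsulfonyl)-9-[(1S)-2,6,6-trimethylcyclohex-2-en-1-yl]nona-2,6-dien-1-yl acetate (both epimers at C9) | CC(=O)OC/C=C(\C)CC/C=C(\C)CC([C@@H]1C(C)=CCCC1(C)C)S(=O)(=O)c1ccccc1 | intermediate
20 | (2E,6E)-3,7-dimethyl-9-[(1S)-2,6,6-trimethylcyclohex-2-en-1-yl]nona-2,6-dien-1-yl acetate | CC(=O)OC/C=C(\C)CC/C=C(\C)CC[C@@H]1C(C)=CCCC1(C)C | intermediate (not isolated)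
21 | (2E,6E)-3,7-dimethyl-9-[(1S)-2,6,6-trimethylcyclohex-2-en-1-yl]nona-2,6-dien-1-ol | OC/C=C(\C)CC/C=C(\C)CC[C@@H]1C(C)=CCCC1(C)C | intermediate
22 | oleic acid, (9Z)-octadec-9-enoic acid | CCCCCCCC/C=C\CCCCCCCC(=O)O | starting material
23 | (2E,6E)-3,7-dimethyl-9-[(1S)-2,6,6-trimethylcyclohex-2-en-1-yl]nona-2,6-dien-1-yl (9Z)-octadec-9-enoate | CCCCCCCC/C=C\CCCCCCCC(=O)OC/C=C(\C)CC/C=C(\C)CC[C@@H]1C(C)=CCCC1(C)C | target

**Step count**
Total: 10 steps. Longest linear sequence: 8 steps (steps 1, 2, 3, 4, 5, 8, 9, 10); steps 6 and 7 make the second half in parallel.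

**Steps most likely to fail**

Step 3 (Proposed new method). β-Hydride elimination from the methyl groups of the rhodacycle, decarbonylation, or thermal 1,5-hydrogen shift of the ring-opened vinylketene may outrun ethylene insertion, or the catalyst may rest as an unreactive η4-vinylketene complex. The fallback uses known chemistry, sets out from 5 and comes back at 10. Purchased 3-ethoxy-2-methylcyclohex-2-en-1-one is methylated at C6 (LDA, MeI, THF, −78 °C) to racemic 3-ethoxy-2,6-dimethylcyclohex-2-en-1-one F1 and once more to 3-ethoxy-2,6,6-trimethylcyclohex-2-en-1-one F2. Compound 6, made from 5 and n-BuLi, adds to the carbonyl group of F2 to give 3-ethoxy-2,6,6-trimethyl-1-[(phenylsulfonyl)methyl]cyclohex-2-en-1-ol F3, and 2 M aq. HCl effects the Stork–Danheiser transposition to 10. In this fallback the six-membered ring is bought instead of built and ethylene is not used.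

Step 5. Elimination of the activated allylic alcohol to a diene, a Mitsunobu displacement too slow at the hindered carbinol so that the hydrazide decomposes first, or partial SN2' displacement that erodes the chirality transfer. The fallback sets out from 11 and comes back at 14. Formylation (acetic formic anhydride, pyridine, 0 °C) gives (1R)-2,4,4-trimethyl-3-[(phenylsulfonyl)methyl]cyclohex-2-en-1-yl formate F4. With Pd(OAc)2 and PBu3 (zerovalent palladium formed in situ) in THF at rt, ionisation with inversion gives the π-allylpalladium formate and loss of CO2 a palladium hydride. The hydride is delivered from the metal face to the more substituted allyl terminus (Tsuji-type formate reduction), that is, anti to the former oxygen as in the diazene route, so the same (S) sulfone 14 should result. The sigmatropic hydrogen delivery is thereby replaced by an ionic, metal-bound one.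

Step 8. Sluggish alkylation of the hindered α-sulfonyl carbanion next to the ring, with competing acyl transfer from the acetate or elimination of the allylic bromide. The fallback sets out from 10 (with 17) and comes back at 19; it joins the halves before the stereocentre is set. The doubly activated CH2 of 10 (sulfone and vinylogous ketone) is alkylated with 17 under mild base (Cs2CO3, DMF, 0 °C) at the sulfone-bearing carbon to give (2E,6E)-3,7-dimethyl-9-(phenylsulfonyl)-9-(2,6,6-trimethyl-3-oxocyclohex-1-en-1-yl)nona-2,6-dien-1-yl acetate F5. The conditions of step 4 then give (2E,6E)-9-[(3R)-3-hydroxy-2,6,6-trimethylcyclohex-1-en-1-yl]-3,7-dimethyl-9-(phenylsulfonyl)nona-2,6-dien-1-yl acetate F6. The conditions of step 5 lead through the allylic sulfonylhydrazine (2E,6E)-3,7-dimethyl-9-{(3S)-3-[1-(2-nitrophenylsulfonyl)hydrazinyl]-2,6,6-trimethylcyclohex-1-en-1-yl}-9-(phenylsulfonyl)nona-2,6-dien-1-yl acetate F7 and the allylic diazene (2E,6E)-9-[(3S)-3-diazenyl-2,6,6-trimethylcyclohex-1-en-1-yl]-3,7-dimethyl-9-(phenylsulfonyl)nona-2,6-dien-1-yl acetate F8 to 19.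

**Further compounds**
F1 | step 3 | 3-ethoxy-2,6-dimethylcyclohex-2-en-1-one (racemic) | CCOC1=C(C)C(=O)C(C)CC1
F2 | step 3 | 3-ethoxy-2,6,6-trimethylcyclohex-2-en-1-one | CCOC1=C(C)C(=O)C(C)(C)CC1
F3 | step 3 | 3-ethoxy-2,6,6-trimethyl-1-[(phenylsulfonyl)methyl]cyclohex-2-en-1-ol (racemic) | CCOC1=C(C)C(O)(CS(=O)(=O)c2ccccc2)C(C)(C)CC1
F4 | step 5 | (1R)-2,4,4-trimethyl-3-[(phenylsulfonyl)methyl]cyclohex-2-en-1-yl formate | O=CO[C@@H]1CCC(C)(C)C(CS(=O)(=O)c2ccccc2)=C1C
F5 | step 8 | (2E,6E)-3,7-dimethyl-9-(phenylsulfonyl)-9-(2,6,6-trimethyl-3-oxocyclohex-1-en-1-yl)nona-2,6-dien-1-yl acetate (racemic at C9) | CC(=O)OC/C=C(\C)CC/C=C(\C)CC(C1=C(C)C(=O)CCC1(C)C)S(=O)(=O)c1ccccc1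
F6 | step 8 | (2E,6E)-9-[(3R)-3-hydroxy-2,6,6-trimethylcyclohex-1-en-1-yl]-3,7-dimethyl-9-(phenylsulfonyl)nona-2,6-dien-1-yl acetate (both epimers at C9) | CC(=O)OC/C=C(\C)CC/C=C(\C)CC(C1=C(C)[C@H](O)CCC1(C)C)S(=O)(=O)c1ccccc1
F7 | step 8 | (2E,6E)-3,7-dimethyl-9-{(3S)-3-[1-(2-nitrophenylsulfonyl)hydrazinyl]-2,6,6-trimethylcyclohex-1-en-1-yl}-9-(phenylsulfonyl)nona-2,6-dien-1-yl acetate | CC(=O)OC/C=C(\C)CC/C=C(\C)CC(C1=C(C)[C@@H](N(N)S(=O)(=O)c2ccccc2[N+](=O)[O-])CCC1(C)C)S(=O)(=O)c1ccccc1
F8 | step 8 | (2E,6E)-9-[(3S)-3-diazenyl-2,6,6-trimethylcyclohex-1-en-1-yl]-3,7-dimethyl-9-(phenylsulfonyl)nona-2,6-dien-1-yl acetate | CC(=O)OC/C=C(\C)CC/C=C(\C)CC(C1=C(C)[C@@H](N=N)CCC1(C)C)S(=O)(=O)c1ccccc1
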